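The route cuts Tsangin C at C4 of its butanone chain (C1 methyl, C2 ketone, C3 methyl-bearing, C4 benzylic), the carbon that holds both the ipso carbon of aryl ring B and the ester oxygen leading to benzoate ring A. This C4 carbinol, with a 3,4,5-trimethoxy ring that arene substitution cannot install, is made with reversed polarity. A sparteine-lithiated primary carbamate carbon captures the aryl boronic ester, the ate complex rearranges by 1,2-migration of the aryl group, and C–B oxidation leaves the C4–O bond. One flask thus sets the R centre beside the chiral-pool C3 centre. The precursor is (R)-2-methylbut-3-enyl N,N-diisopropylcarbamate, whose vinyl group is a latent acetyl.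

Key step: step 4

Remark (assumption): compounds 1, 2, 6 and 11 and (−)-sparteine are taken as purchasable; locants C1–C4 and ring letters A and B are those defined above, and the target is the anti (3S,4R) isomer.

Step 1
Reactants: 1 methyl (S)-3-hydroxy-2-methylpropanoate; 2 N,N-diisopropylcarbamoyl chloride
Product: 3 methyl (S)-3-[(diisopropylcarbamoyl)oxy]-2-methylpropanoate
Conditions: 2 (1.2 equiv), Et3N, DMAP (cat.), CH2Cl2, reflux
Reagents that add atoms: none
Why: O-carbamoylation of a primary alcohol (nucleophilic acyl substitution at the carbamoyl chloride with DMAP catalysis) should be clean because Et3N cannot enolise the ester, so the stereocentre is carried through unchanged and the later directing and leaving group is in place from the first step.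

Step 2
Reactants: 3 methyl (S)-3-[(diisopropylcarbamoyl)oxy]-2-methylpropanoate
Product: 4 (S)-2-methyl-3-oxopropyl N,N-diisopropylcarbamate
Conditions: i-Bu2AlH (1.1 equiv), CH2Cl2, −78 °C; MeOH, then aq. potassium sodium tartrate; used crude
Reagents that add atoms: none
Why: Partial ester reduction with i-Bu2AlH at −78 °C should stop at the aldehyde because only one hydride is delivered before the quench, while the hindered N,N-diisopropylcarbamate is inert at this temperature and the non-basic medium leaves the α-stereocentre intact.

Step 3
Reactants: 4 (S)-2-methyl-3-oxopropyl N,N-diisopropylcarbamate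
Product: 5 (R)-2-methylbut-3-en-1-yl N,N-diisopropylcarbamate
Conditions: Ph3PCH3Br (1.3 equiv), KN(SiMe3)2 (1.2 equiv), THF, 0 °C; then crude 4, −78 → 0 °C
Reagents that add atoms: methyltriphenylphosphonium bromide, C[P+](c1ccccc1)(c1ccccc1)c1ccccc1.[Br-]
Why: Wittig methylenation with the pre-formed ylide (no excess base) at −78 °C should convert the aldehyde to the vinyl group faster than α-deprotonation can epimerise the centre or expel the β-carbamate, and the centre keeps its geometry (the descriptor changes from S to R through the priority rules alone).

Step 4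
Reactants: 5 (R)-2-methylbut-3-en-1-yl N,N-diisopropylcarbamate; 6 4,4,5,5-tetramethyl-2-(3,4,5-trimethoxyphenyl)-1,3,2-dioxaborolane
Product: 10 (1R,2R)-2-methyl-1-(3,4,5-trimethoxyphenyl)but-3-en-1-ol, via lithiated carbamate 7 (not isolated), via boronate complex 8 (not isolated), via secondary boronic ester 9 (not isolated)
Conditions: s-BuLi (1.3 equiv), (−)-sparteine (1.3 equiv), Et2O, −78 °C, 5 h; 6 (1.5 equiv), −78 °C, 1 h; MgBr2·OEt2, −78 °C → reflux; then NaOH, H2O2, THF, 0 °C → rt
Reagents that add atoms: hydrogen peroxide, OO
Why: Lithiation–borylation (carbamate-directed asymmetric deprotonation followed by a 1,2-metallate rearrangement): s-BuLi/(−)-sparteine, held by the carbamate carbonyl, removes the pro-S hydrogen of the OCH2 group to give the α-oxy organolithium 7, configurationally stable at −78 °C, which attacks the boron of 6 with retention to give ate complex 8. On warming with MgBr2·OEt2 the electron-rich aryl group migrates from boron to carbon anti to the departing carbamate (inversion) to give 9, and NaOH/H2O2 then exchanges boron for oxygen with retention, so the aryl–C4 and C4–O bonds both arise in this flask and no ring is formed. The closest known reaction type is the homologation of aryl pinacol boronates with sparteine-lithiated primary alkyl carbamates and oxidation to secondary benzylic alcohols, applied here to a β-branched homoallylic carbamate. The new centre (R, anti to the C3 methyl) is set by reagent control in the choice between the two diastereotopic hydrogens and relayed by three stereospecific events (retention, inversion, retention), while the chiral-pool centre takes no part. The step needs α-oxy over allylic deprotonation, which the complex-induced proximity of the base to the carbamate and the low kinetic acidity of the tertiary allylic C–H should secure, and it needs the sparteine bias to override any preference of the resident centre, which is expected for β-branched primary carbamates. Aryl migration in preference to pinacol-oxygen migration is secured by the high migratory aptitude of the trimethoxyphenyl group.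

Step 5
Reactants: 10 (1R,2R)-2-methyl-1-(3,4,5-trimethoxyphenyl)but-3-en-1-ol; 11 3,4,5-trimethoxybenzoyl chloride
Product: 12 (1R,2R)-2-methyl-1-(3,4,5-trimethoxyphenyl)but-3-en-1-yl 3,4,5-trimethoxybenzoate
Conditions: 11 (1.3 equiv), Et3N, DMAP (cat.), CH2Cl2, 0 °C → rt
Reagents that add atoms: none
Why: DMAP-catalysed esterification of the secondary benzylic alcohol with the acid chloride (acyl transfer through the N-acylpyridinium ion) breaks no bond at either stereocentre, leaves the alkene untouched and masks the hydroxyl before the ketone is unveiled, which forestalls retro-aldol cleavage of a free β-hydroxy ketone.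

Step 6
Reactants: 12 (1R,2R)-2-methyl-1-(3,4,5-trimethoxyphenyl)but-3-en-1-yl 3,4,5-trimethoxybenzoate
Product: 13 Tsangin C, (1R,2S)-2-methyl-3-oxo-1-(3,4,5-trimethoxyphenyl)butyl 3,4,5-trimethoxybenzoate
Conditions: PdCl2 (10 mol%), CuCl (1 equiv), O2 (1 atm), DMF/H2O (7:1), rt
Reagents that add atoms: water, O
Why: Tsuji–Wacker oxidation, in which divalent palladium activates the monosubstituted alkene for Markovnikov attack of water, β-hydride elimination and tautomerisation give the methyl ketone and CuCl/O2 returns zerovalent palladium to the divalent state, runs without base and should therefore leave the C3 centre α to the new ketone, the C4 benzoate and the aryl ethers untouched.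

Compound list
1 | methyl (S)-3-hydroxy-2-methylpropanoate | OC[C@H](C)C(=O)OC | starting material
2 | N,N-diisopropylcarbamoyl chloride | CC(C)N(C(C)C)C(Cl)=O | starting material
3 | methyl (S)-3-[(diisopropylcarbamoyl)oxy]-2-methylpropanoate | CC(C)N(C(C)C)C(=O)OC[C@H](C)C(=O)OC | intermediate
4 | (S)-2-methyl-3-oxopropyl N,N-diisopropylcarbamate | CC(C)N(C(C)C)C(=O)OC[C@H](C)C=O | intermediate
5 | (R)-2-methylbut-3-en-1-yl N,N-diisopropylcarbamate | CC(C)N(C(C)C)C(=O)OC[C@H](C)C=C | intermediate
6 | 4,4,5,5-tetramethyl-2-(3,4,5-trimethoxyphenyl)-1,3,2-dioxaborolane | COc1cc(B2OC(C)(C)C(C)(C)O2)cc(OC)c1OC | starting material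
7 | (1S,2R)-1-lithio-2-methylbut-3-en-1-yl N,N-diisopropylcarbamate (sparteine-bound) | CC(C)N(C(C)C)C(=O)O[C@@H]([Li])[C@H](C)C=C | intermediate
8 | lithium [(1S,2R)-1-[(diisopropylcarbamoyl)oxy]-2-methylbut-3-en-1-yl](pinacolato)(3,4,5-trimethoxyphenyl)borate | CC(C)N(C(C)C)C(=O)O[C@@H]([B-]1(c2cc(OC)c(OC)c(OC)c2)OC(C)(C)C(C)(C)O1)[C@H](C)C=C.[Li+] | intermediate
9 | 4,4,5,5-tetramethyl-2-[(1R,2S)-2-methyl-1-(3,4,5-trimethoxyphenyl)but-3-en-1-yl]-1,3,2-dioxaborolane | COc1cc([C@H](B2OC(C)(C)C(C)(C)O2)[C@H](C)C=C)cc(OC)c1OC | intermediate
10 | (1R,2R)-2-methyl-1-(3,4,5-trimethoxyphenyl)but-3-en-1-ol | O[C@@H](c1cc(OC)c(OC)c(OC)c1)[C@H](C)C=C | intermediate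
11 | 3,4,5-trimethoxybenzoyl chloride | COc1cc(C(Cl)=O)cc(OC)c1OC | starting material
12 | (1R,2R)-2-methyl-1-(3,4,5-trimethoxyphenyl)but-3-en-1-yl 3,4,5-trimethoxybenzoate | COc1cc(C(=O)O[C@@H](c2cc(OC)c(OC)c(OC)c2)[C@H](C)C=C)cc(OC)c1OC | intermediate
13 | Tsangin C, (1R,2S)-2-methyl-3-oxo-1-(3,4,5-trimethoxyphenyl)butyl 3,4,5-trimethoxybenzoate | COc1cc(C(=O)O[C@@H](c2cc(OC)c(OC)c(OC)c2)[C@H](C)C(C)=O)cc(OC)c1OC | target

Total step count: 6. Longest linear sequence: 6 steps (1 → 3 → 4 → 5 → 10 → 12 → 13).

Steps most likely to fail

Step 4. The sparteine preference and the resident β-methyl centre may be mismatched, so that proton removal is incomplete or poorly selective. The 1,2-migration may also be slow, so that the ate complex dissociates on warming and the lithiated carbamate decomposes. The fallback builds the C3–C4 bond instead and sets out from 11. Rosenmund reduction (H2, Pd/BaSO4, 2,6-lutidine, THF) would give 3,4,5-trimethoxybenzaldehyde F1. Asymmetric (E)-crotylboration follows, with the diisopinocampheylborane reagent made from (E)-but-2-ene, n-BuLi/KOt-Bu, (+)-Ipc2BOMe and BF3·OEt2 (THF, −78 °C; then NaOH, H2O2). It should add the crotyl group to the Re face of the aldehyde through a chair transition state and give the anti alcohol, rejoining the route at 10.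

Step 3. The basic ylide may deprotonate aldehyde 4 at its α-carbon, which would expel the β-carbamate (E1cB) or erode the stereocentre before olefination. The fallback sets out from 1 and carries the oxygen as a silyl ether, a far poorer leaving group, through the aldehyde stage. Silylation (t-BuMe2SiCl, imidazole, DMF) would give methyl (S)-3-[(tert-butyldimethylsilyl)oxy]-2-methylpropanoate F2. Reduction with i-Bu2AlH at −78 °C would give (S)-3-[(tert-butyldimethylsilyl)oxy]-2-methylpropanal F3, and Wittig methylenation would give (R)-tert-butyldimethyl[(2-methylbut-3-en-1-yl)oxy]silane F4. Desilylation with Bu4NF would give (R)-2-methylbut-3-en-1-ol F5, handled in solution because of its volatility. Carbamoylation with 2 (Et3N, CH2Cl2, reflux) rejoins the route at 5.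

Step 6. Hydroxypalladation may be steered to the terminal carbon by the homoallylic ester oxygen, the double bond may migrate through palladium hydride, or the acid released may cause enolisation at C3 or loss of the benzylic benzoate once the ketone is formed. The fallback sets out from 12 and avoids palladium and acid. Mukaiyama hydration (Co(acac)2, PhSiH3, O2, THF, rt) would give (1R,2R)-3-hydroxy-2-methyl-1-(3,4,5-trimethoxyphenyl)butyl 3,4,5-trimethoxybenzoate F6 as a mixture of carbinol epimers. Oxidation with Dess–Martin periodinane (NaHCO3, CH2Cl2) converges both epimers on 13.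

Further compounds
F1 | step 4 | 3,4,5-trimethoxybenzaldehyde | COc1cc(C=O)cc(OC)c1OC
F2 | step 3 | methyl (S)-3-[(tert-butyldimethylsilyl)oxy]-2-methylpropanoate | CC(C)(C)[Si](C)(C)OC[C@H](C)C(=O)OC
F3 | step 3 | (S)-3-[(tert-butyldimethylsilyl)oxy]-2-methylpropanal | CC(C)(C)[Si](C)(C)OC[C@H](C)C=O
F4 | step 3 | (R)-tert-butyldimethyl[(2-methylbut-3-en-1-yl)oxy]silane | CC(C)(C)[Si](C)(C)OC[C@H](C)C=C
F5 | step 3 | (R)-2-methylbut-3-en-1-ol | OC[C@H](C)C=C
F6 | step 6 | (1R,2R)-3-hydroxy-2-methyl-1-(3,4,5-trimethoxyphenyl)butyl 3,4,5-trimethoxybenzoate (both C3 epimers) | COc1cc(C(=O)O[C@@H](c2cc(OC)c(OC)c(OC)c2)[C@H](C)C(C)O)cc(OC)c1OC
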